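**Plan**

1. Numbering (germacrane): ring C1–C10; cis-oxirane on C1/C10 (methyl C14 on C10); trans-oxirane on C4/C5 (methyl C15 on C4); acetate on C6; isopropyl C11 (C12, C13) on C7; angelate on C8.
2. Retrosynthesis: the C8 angelate and C6 acetate are removed, then both oxiranes, and isopropyl is taken back to isopropenyl; this leaves a (1(10)Z,4E)-cyclodecadiene with C6–OH, C7–isopropenyl and C8–OSi.
3. Enabling feature: the C6 carbinol is allylic to C4=C5 and vicinal to C7, which carries the three-carbon branch C11–C13; this is the retron of a [2,3]-Wittig shift. Cutting C6–C7 and joining O6 to C12 gives a 13-membered diallylic ether (ring O, C6, C5, C4, C3, C2, C1, C10, C9, C8, C7, C11, C12) in which C6–H is allylic and α to oxygen and O–C12–C11=C7 is the migrating allyl unit.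
4. The ether is cut at O–C12 (Williamson) and the chain at C7=C11 (Still–Gennari), C9–C10 (alkenyl Grignard/CuI opening of (S)-glycidate) and C1=C10 (iodo-Wittig), back to geraniol (C2–C6, C15).
5. Forward order: acyclic C15 chain, 13-membered ether, ring contraction to the ten-membered carbocycle, isopropenyl hydrogenation, C4–C5 oxirane, acetate, C1–C10 oxirane, angelate.
6. Stereochemistry: C8 from methyl (S)-glycidate; C6 and C7 from the ring contraction (Z geometry of C7=C11 and the C8 silyloxy group); C4/C5 by delivery from the C6 hydroxyl; C1/C10 by Shi catalyst control; alkene geometries from geraniol (4E), the iodo-Wittig step (1(10)Z) and the Still–Gennari step (C12 cis to C8).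

Key step: step 13

Remark: the side-chain ester is read as the (Z)-2-methylbut-2-enoate (angelate), the C1–C10 oxirane as cis and the C4–C5 oxirane as trans, as the target SMILES encodes; in the numbering above the target is 1R,4S,5S,6R,7R,8S,10S.

**Route**

Step 1
Reactants: 1 geraniol
Product: 3 geranyl 4-methoxybenzyl ether
Conditions: NaH, 2, Bu4NI (cat.), THF/DMF, 0 °C to rt
Reagents that add atoms: 4-methoxybenzyl chloride (2), COc1ccc(CCl)cc1
Why: Williamson etherification of the primary allylic alkoxide with the benzylic chloride should proceed cleanly and leaves the E alkene (later C4=C5) untouched.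

Step 2
Reactants: 3 geranyl 4-methoxybenzyl ether
Product: 5 racemic 6,7-epoxygeranyl 4-methoxybenzyl ether
Conditions: 4 (1.0 equiv), NaHCO3, CH2Cl2, −20 to 0 °C
Reagents that add atoms: 3-chloroperoxybenzoic acid (4), OOC(=O)c1cccc(Cl)c1
Why: Prilezhaev epoxidation should select the distal trisubstituted alkene because the proximal one is deactivated by the allylic ether oxygen, and the racemic stereocentre is destroyed in step 3.

Step 3
Reactants: 5 racemic 6,7-epoxygeranyl 4-methoxybenzyl ether
Product: 7 (4E)-6-[(4-methoxybenzyl)oxy]-4-methylhex-4-enal, via vicinal diol 6 (not isolated)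
Conditions: H5IO6, THF/H2O, 0 °C
Reagents that add atoms: none
Why: Hydrolysis of the trisubstituted epoxide followed by Malaprade glycol cleavage with periodic acid should give the aldehyde (later C1) and acetone without touching the PMB ether.

Step 4
Reactants: 7 (4E)-6-[(4-methoxybenzyl)oxy]-4-methylhex-4-enal; 8 ethyltriphenylphosphonium iodide
Product: 10 1-({[(2E,6Z)-7-iodo-3-methylocta-2,6-dien-1-yl]oxy}methyl)-4-methoxybenzene
Conditions: 8, n-BuLi, THF, 0 °C; 9, −78 °C; NaN(SiMe3)2, −78 °C; then 7, −78 °C to rt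
Reagents that add atoms: iodine (9), II
Why: Stork–Zhao-type Wittig olefination with the α-iodo ylide made in the flask should give the (Z)-2-iodoalkene under kinetic low-temperature control, which fixes the cis geometry of the later C1=C10 alkene.

Step 5
Reactants: 10 the (2E,6Z)-alkenyl iodide; 11 methyl (S)-glycidate
Product: 14 methyl (2S,4Z,8E)-2-hydroxy-10-[(4-methoxybenzyl)oxy]-4,8-dimethyldeca-4,8-dienoate, via alkenyllithium 12 (not isolated), via alkenylmagnesium bromide 13 (not isolated)
Conditions: t-BuLi (2.1 equiv), Et2O, −78 °C; MgBr2·OEt2; CuI (10 mol %), 11, THF, −40 to −20 °C; then H2O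
Reagents that add atoms: none
Why: Iodine–lithium exchange with retention of alkene geometry, transmetalation to the Grignard reagent and CuI-catalysed SN2 opening of the epoxide at its CH2 terminus should form C9–C10, and the C8 stereocentre is taken unchanged from (S)-glycidate.

Step 6
Reactants: 14 the α-hydroxy ester
Product: 16 methyl (2S,4Z,8E)-2-[(tert-butyldimethylsilyl)oxy]-10-[(4-methoxybenzyl)oxy]-4,8-dimethyldeca-4,8-dienoate
Conditions: 15, imidazole, DMF, rt
Reagents that add atoms: tert-butyldimethylsilyl chloride (15), CC(C)(C)[Si](C)(C)Cl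
Why: Imidazole-promoted silylation of the secondary alcohol should protect C8–OH with a group that survives strong base and is bulky enough to steer step 13.

Step 7
Reactants: 16 the α-silyloxy ester
Product: 17 (2S,4Z,8E)-2-[(tert-butyldimethylsilyl)oxy]-10-[(4-methoxybenzyl)oxy]-4,8-dimethyldeca-4,8-dienal
Conditions: i-Bu2AlH (1.1 equiv), CH2Cl2, −78 °C; MeOH, then aq. KNaC4H4O6
Reagents that add atoms: none
Why: Partial reduction of the α-silyloxy methyl ester by i-Bu2AlH should stop at the aldehyde (C7) through the low-temperature aluminium hemiacetal, and immediate use limits epimerisation at C8.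

Step 8
Reactants: 17 the α-silyloxy aldehyde; 18 ethyl 2-[bis(2,2,2-trifluoroethoxy)phosphoryl]propanoate
Product: 19 ethyl (2Z,4S,6Z,10E)-4-[(tert-butyldimethylsilyl)oxy]-12-[(4-methoxybenzyl)oxy]-2,6,10-trimethyldodeca-2,6,10-trienoate
Conditions: 18, KN(SiMe3)2, 18-crown-6, THF, −78 °C; then 17
Reagents that add atoms: none
Why: The Still–Gennari variant of the Horner–Wadsworth–Emmons olefination should give the (Z)-trisubstituted enoate kinetically, which places C12 cis to C8 on the C7=C11 alkene.

Step 9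
Reactants: 19 the (Z)-enoate
Product: 20 (2Z,4S,6Z,10E)-4-[(tert-butyldimethylsilyl)oxy]-12-[(4-methoxybenzyl)oxy]-2,6,10-trimethyldodeca-2,6,10-trien-1-ol
Conditions: i-Bu2AlH (2.5 equiv), CH2Cl2, −78 °C; aq. KNaC4H4O6
Reagents that add atoms: none
Why: 1,2-Reduction of the enoate by i-Bu2AlH should give the (Z)-allylic alcohol (C12–OH) without change of alkene geometry.

Step 10
Reactants: 20 the (Z)-allylic alcohol
Product: 23 1-[({(2E,6Z,9S,10Z)-9-[(tert-butyldimethylsilyl)oxy]-12-chloro-3,7,11-trimethyldodeca-2,6,10-trien-1-yl}oxy)methyl]-4-methoxybenzene, via allylic mesylate 22 (not isolated)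
Conditions: MsCl, 2,4,6-collidine, 21, DMF, 0 °C
Reagents that add atoms: lithium chloride (21), [Li+].[Cl-]
Why: Mesylation in the flask followed by SN2 displacement with chloride (Collington–Meyers chlorination) should convert the primary allylic alcohol to the chloride without allylic transposition or loss of Z geometry.

Step 11
Reactants: 23 the allylic chloride PMB ether
Product: 24 (2E,6Z,9S,10Z)-9-[(tert-butyldimethylsilyl)oxy]-12-chloro-3,7,11-trimethyldodeca-2,6,10-trien-1-ol
Conditions: DDQ, CH2Cl2/pH 7 phosphate buffer, 0 °C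
Reagents that add atoms: none
Why: Oxidative PMB cleavage by DDQ (benzylic oxocarbenium ion hydrolysed by water) should free the C6 allylic alcohol while the silyl ether and the allylic chloride stay intact.

Step 12
Reactants: 24 the chloro alcohol
Product: 26 (3Z,5S,7Z,11E)-5-[(tert-butyldimethylsilyl)oxy]-3,7,11-trimethyl-1-oxacyclotrideca-3,7,11-triene, via sodium alkoxide 25 (not isolated)
Conditions: NaH, 15-crown-5 (cat.), THF, high dilution with slow addition of 24, 45 °C
Reagents that add atoms: none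
Why: Intramolecular Williamson etherification (SN2 of the C6 alkoxide at the primary allylic C12 chloride) under high dilution should close the 13-membered diallylic ether without touching any stereocentre.

Step 13
Reactants: 26 the 13-membered diallylic ether
Product: 28 (1S,2E,6Z,9S,10S)-9-[(tert-butyldimethylsilyl)oxy]-3,7-dimethyl-10-(prop-1-en-2-yl)cyclodeca-2,6-dien-1-ol, via C6-lithiated ether 27 (not isolated)
Conditions: n-BuLi, THF/hexane, −78 to −20 °C; then H2O
Reagents that add atoms: none
Why: n-BuLi removes a proton from the C6 methylene, which is allylic to C4=C5 and α to the ether oxygen, and the α-oxy allyllithium 27 undergoes a concerted [2,3]-sigmatropic (Wittig) shift through a five-centre envelope (C6, O, C12, C11, C7) in which C6–C7 forms and O–C12 breaks. The closest known reaction type is the [2,3]-Wittig ring contraction of 13-membered diallylic ethers to ten-membered carbocyclic homoallylic alcohols. The ten-membered ring is closed transannularly, formally a 10-exo-trig attack of C6 on C7 of the C7=C11 alkene, with the oxygen bridge released as the C6 alkoxide and C11=C12 emerging as the isopropenyl group. For C6 against C7, the cis arrangement of C12 and C8 on the alkene together with the exo position of the C5 vinyl arm in the envelope should give the syn product, with the C6 oxygen cis to the C7 isopropenyl group on the ring; for C7 against C8, H8 eclipses the alkene to avoid A(1,3) strain with C12, the bulky silyloxy group points away from the ring and C6 attacks anti to the C8–O bond, which places the isopropenyl group trans to the C8 oxygen. The step needs lithiation at C6 and not at C12, which is expected because C6 is the unhindered methylene next to a CH alkene terminus, whereas C12 is flanked by the fully substituted C11 and a shift from C12 would have to build a quaternary centre at C4. The E geometry of C4=C5 and the Z geometry of C1=C10 are not involved and are carried into the product.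

Step 14
Reactants: 28 the isopropenyl cyclodecadienol
Product: 29 (1S,2E,6Z,9S,10S)-9-[(tert-butyldimethylsilyl)oxy]-3,7-dimethyl-10-(propan-2-yl)cyclodeca-2,6-dien-1-ol
Conditions: H2 (1 atm), RhCl(PPh3)3 (10 mol %), benzene/EtOH, rt
Reagents that add atoms: none
Why: Homogeneous hydrogenation with RhCl(PPh3)3 should reduce the unhindered 1,1-disubstituted isopropenyl alkene much faster than the two trisubstituted ring alkenes and creates no stereocentre.

Step 15
Reactants: 29 the isopropyl cyclodecadienol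
Product: 31 (1(10)Z,4S,5S,6R,7S,8S)-8-[(tert-butyldimethylsilyl)oxy]-4,5-epoxygermacr-1(10)-en-6-ol
Conditions: VO(acac)2 (5 mol %), 30, CH2Cl2, 0 °C
Reagents that add atoms: tert-butyl hydroperoxide (30), CC(C)(C)OO
Why: Vanadium-catalysed hydroxyl-directed epoxidation should act only on the allylic C4=C5 alkene, and because H6 eclipses the alkene to avoid A(1,3) strain with the cis methyl C15 the C6 oxygen sits on the exposed outer face (C7 and the ring on the inner face), so oxygen is delivered syn to the hydroxyl to give the threo (4S,5S) oxirane.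

Step 16
Reactants: 31 the epoxy alcohol
Product: 33 (1(10)Z,4S,5S,6R,7S,8S)-6-acetoxy-8-[(tert-butyldimethylsilyl)oxy]-4,5-epoxygermacr-1(10)-ene
Conditions: 32, pyridine, DMAP (5 mol %), CH2Cl2, rt
Reagents that add atoms: acetic anhydride (32), CC(=O)OC(C)=O
Why: DMAP-catalysed acylation should install the C6 acetate with retention, since only the O–H bond is broken.

Step 17
Reactants: 33 the epoxy acetate
Product: 35 (1R,4S,5S,6R,7S,8S,10S)-6-acetoxy-8-[(tert-butyldimethylsilyl)oxy]-1,10:4,5-diepoxygermacrane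
Conditions: D-fructose-derived Shi ketone (30 mol %), 34 (as 2KHSO5·KHSO4·K2SO4), K2CO3, Bu4NHSO4, MeCN/dimethoxymethane/aq. Na2B4O7 buffer (pH 10.5), 0 °C
Reagents that add atoms: potassium peroxymonosulfate (34), [K+].[O-]S(=O)(=O)OO
Why: Shi asymmetric epoxidation through the spiro dioxirane transition state should deliver oxygen to the face of the only remaining alkene that corresponds to (1R,10S), by analogy with the sense found for 1-substituted cycloalkenes of the same substitution pattern, and the cis geometry of C1=C10 is retained in the oxirane.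

Step 18
Reactants: 35 the diepoxy silyl ether
Product: 36 (1R,4S,5S,6R,7R,8S,10S)-6-acetoxy-1,10:4,5-diepoxygermacran-8-ol
Conditions: Bu4NF, AcOH (1:1), THF, 0 °C to rt
Reagents that add atoms: none
Why: Fluoride-mediated desilylation buffered with acetic acid should free C8–OH without acetate migration or oxirane opening.

Step 19
Reactants: 36 the diepoxy alcohol; 37 angelic acid
Product: 38 (1R,4S,5S,6R,7R,8S,10S)-6-acetoxy-1,10:4,5-diepoxygermacran-8-yl (2Z)-2-methylbut-2-enoate
Conditions: 37, 2,4,6-trichlorobenzoyl chloride, Et3N, toluene, rt; then 36, 80 °C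
Reagents that add atoms: none
Why: Yamaguchi-type esterification through the mixed 2,4,6-trichlorobenzoic anhydride, run without a nucleophilic catalyst, should acylate C8–OH with retention and without isomerising the (Z)-2-methylbut-2-enoyl group to the tiglate.

**Compound list**

1 | geraniol, (2E)-3,7-dimethylocta-2,6-dien-1-ol | CC(C)=CCC/C(C)=C/CO | starting material
2 | 4-methoxybenzyl chloride | COc1ccc(CCl)cc1 | starting material
3 | geranyl 4-methoxybenzyl ether | COc1ccc(COC/C=C(\C)CCC=C(C)C)cc1 | intermediate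
4 | 3-chloroperoxybenzoic acid | OOC(=O)c1cccc(Cl)c1 | starting material
5 | 2-{(3E)-5-[(4-methoxybenzyl)oxy]-3-methylpent-3-en-1-yl}-3,3-dimethyloxirane, racemic | COc1ccc(COC/C=C(\C)CCC2OC2(C)C)cc1 | intermediate
6 | (6E)-8-[(4-methoxybenzyl)oxy]-2,6-dimethyloct-6-ene-2,3-diol, racemic | COc1ccc(COC/C=C(\C)CCC(O)C(C)(C)O)cc1 | intermediate
7 | (4E)-6-[(4-methoxybenzyl)oxy]-4-methylhex-4-enal | COc1ccc(COC/C=C(\C)CCC=O)cc1 | intermediate
8 | ethyltriphenylphosphonium iodide | CC[P+](c1ccccc1)(c1ccccc1)c1ccccc1.[I-] | starting material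
9 | iodine | II | starting material
10 | 1-({[(2E,6Z)-7-iodo-3-methylocta-2,6-dien-1-yl]oxy}methyl)-4-methoxybenzene | COc1ccc(COC/C=C(\C)CC/C=C(/C)I)cc1 | intermediate
11 | methyl (2S)-oxirane-2-carboxylate, methyl (S)-glycidate | COC(=O)[C@@H]1CO1 | starting material
12 | alkenyllithium from 10 (Li in place of I, geometry retained) | COc1ccc(COC/C=C(\C)CC/C=C(/C)[Li])cc1 | intermediate
13 | alkenylmagnesium bromide from 12 | COc1ccc(COC/C=C(\C)CC/C=C(/C)[Mg]Br)cc1 | intermediate
14 | methyl (2S,4Z,8E)-2-hydroxy-10-[(4-methoxybenzyl)oxy]-4,8-dimethyldeca-4,8-dienoate | COC(=O)[C@@H](O)C/C(C)=C\CC/C(C)=C/COCc1ccc(OC)cc1 | intermediate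
15 | tert-butyldimethylsilyl chloride | CC(C)(C)[Si](C)(C)Cl | starting material
16 | methyl (2S,4Z,8E)-2-[(tert-butyldimethylsilyl)oxy]-10-[(4-methoxybenzyl)oxy]-4,8-dimethyldeca-4,8-dienoate | COC(=O)[C@@H](O[Si](C)(C)C(C)(C)C)C/C(C)=C\CC/C(C)=C/COCc1ccc(OC)cc1 | intermediate
17 | (2S,4Z,8E)-2-[(tert-butyldimethylsilyl)oxy]-10-[(4-methoxybenzyl)oxy]-4,8-dimethyldeca-4,8-dienal | O=C[C@@H](O[Si](C)(C)C(C)(C)C)C/C(C)=C\CC/C(C)=C/COCc1ccc(OC)cc1 | intermediate
18 | ethyl 2-[bis(2,2,2-trifluoroethoxy)phosphoryl]propanoate | CCOC(=O)C(C)P(=O)(OCC(F)(F)F)OCC(F)(F)F | starting material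
19 | ethyl (2Z,4S,6Z,10E)-4-[(tert-butyldimethylsilyl)oxy]-12-[(4-methoxybenzyl)oxy]-2,6,10-trimethyldodeca-2,6,10-trienoate | CCOC(=O)/C(C)=C\[C@@H](O[Si](C)(C)C(C)(C)C)C/C(C)=C\CC/C(C)=C/COCc1ccc(OC)cc1 | intermediate
20 | (2Z,4S,6Z,10E)-4-[(tert-butyldimethylsilyl)oxy]-12-[(4-methoxybenzyl)oxy]-2,6,10-trimethyldodeca-2,6,10-trien-1-ol | OC/C(C)=C\[C@@H](O[Si](C)(C)C(C)(C)C)C/C(C)=C\CC/C(C)=C/COCc1ccc(OC)cc1 | intermediate
21 | lithium chloride | [Li+].[Cl-] | starting material
22 | methanesulfonate of 20 | CS(=O)(=O)OC/C(C)=C\[C@@H](O[Si](C)(C)C(C)(C)C)C/C(C)=C\CC/C(C)=C/COCc1ccc(OC)cc1 | intermediate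
23 | 1-[({(2E,6Z,9S,10Z)-9-[(tert-butyldimethylsilyl)oxy]-12-chloro-3,7,11-trimethyldodeca-2,6,10-trien-1-yl}oxy)methyl]-4-methoxybenzene | ClC/C(C)=C\[C@@H](O[Si](C)(C)C(C)(C)C)C/C(C)=C\CC/C(C)=C/COCc1ccc(OC)cc1 | intermediate
24 | (2E,6Z,9S,10Z)-9-[(tert-butyldimethylsilyl)oxy]-12-chloro-3,7,11-trimethyldodeca-2,6,10-trien-1-ol | ClC/C(C)=C\[C@@H](O[Si](C)(C)C(C)(C)C)C/C(C)=C\CC/C(C)=C/CO | intermediate
25 | sodium alkoxide of 24 | ClC/C(C)=C\[C@@H](O[Si](C)(C)C(C)(C)C)C/C(C)=C\CC/C(C)=C/C[O-].[Na+] | intermediate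
26 | (3Z,5S,7Z,11E)-5-[(tert-butyldimethylsilyl)oxy]-3,7,11-trimethyl-1-oxacyclotrideca-3,7,11-triene | O1C/C(C)=C\[C@@H](O[Si](C)(C)C(C)(C)C)C/C(C)=C\CC/C(C)=C/C1 | intermediate
27 | 26 lithiated at the OCH2 carbon next to the E alkene (C6) | O1C/C(C)=C\[C@@H](O[Si](C)(C)C(C)(C)C)C/C(C)=C\CC/C(C)=C/C1[Li] | intermediate
28 | (1S,2E,6Z,9S,10S)-9-[(tert-butyldimethylsilyl)oxy]-3,7-dimethyl-10-(prop-1-en-2-yl)cyclodeca-2,6-dien-1-ol | CC(C)(C)[Si](C)(C)O[C@H]1C/C(C)=C\CC/C(C)=C/[C@H](O)[C@@H]1C(C)=C | intermediate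
29 | (1S,2E,6Z,9S,10S)-9-[(tert-butyldimethylsilyl)oxy]-3,7-dimethyl-10-(propan-2-yl)cyclodeca-2,6-dien-1-ol | CC(C)(C)[Si](C)(C)O[C@H]1C/C(C)=C\CC/C(C)=C/[C@H](O)[C@@H]1C(C)C | intermediate
30 | tert-butyl hydroperoxide | CC(C)(C)OO | starting material
31 | (1(10)Z,4S,5S,6R,7S,8S)-8-[(tert-butyldimethylsilyl)oxy]-4,5-epoxygermacr-1(10)-en-6-ol | CC(C)(C)[Si](C)(C)O[C@H]1C/C(C)=C\CC[C@]2(C)O[C@H]2[C@H](O)[C@@H]1C(C)C | intermediate
32 | acetic anhydride | CC(=O)OC(C)=O | starting material
33 | (1(10)Z,4S,5S,6R,7S,8S)-6-acetoxy-8-[(tert-butyldimethylsilyl)oxy]-4,5-epoxygermacr-1(10)-ene | CC(C)(C)[Si](C)(C)O[C@H]1C/C(C)=C\CC[C@]2(C)O[C@H]2[C@H](OC(C)=O)[C@@H]1C(C)C | intermediate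
34 | potassium peroxymonosulfate | [K+].[O-]S(=O)(=O)OO | starting material
35 | (1R,4S,5S,6R,7S,8S,10S)-6-acetoxy-8-[(tert-butyldimethylsilyl)oxy]-1,10:4,5-diepoxygermacrane | CC(C)(C)[Si](C)(C)O[C@H]1C[C@]2(C)O[C@@H]2CC[C@]2(C)O[C@H]2[C@H](OC(C)=O)[C@@H]1C(C)C | intermediate
36 | (1R,4S,5S,6R,7R,8S,10S)-6-acetoxy-1,10:4,5-diepoxygermacran-8-ol | O[C@H]1C[C@]2(C)O[C@@H]2CC[C@]2(C)O[C@H]2[C@H](OC(C)=O)[C@@H]1C(C)C | intermediate
37 | angelic acid, (2Z)-2-methylbut-2-enoic acid | C/C=C(/C)C(=O)O | starting material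
38 | (1R,4S,5S,6R,7R,8S,10S)-6-acetoxy-1,10:4,5-diepoxygermacran-8-yl (2Z)-2-methylbut-2-enoate | C/C=C(/C)C(=O)O[C@H]1C[C@]2(C)O[C@@H]2CC[C@]2(C)O[C@H]2[C@H](OC(C)=O)[C@@H]1C(C)C | target

**Step count and risks**

Total steps: 19. Longest linear sequence: 19 (from geraniol; all other building blocks are commercial).

Steps most likely to fail:

1. Step 13. Lithiation may take place at C12 (or at the allylic C8–H) instead of C6, which would lead to a shift onto C4 or to loss of the silyloxy group. The carbanion may also add to the wrong face of C7 or through the endo envelope, giving a C6 or C7 epimer. Fallback: the ether detour is dropped and the same C6–C7 bond is formed by a carbonyl allylation. From 24, MnO2 oxidation of the allylic alcohol would give (2E,6Z,9S,10Z)-9-[(tert-butyldimethylsilyl)oxy]-12-chloro-3,7,11-trimethyldodeca-2,6,10-trienal F1. An intramolecular Nozaki–Hiyama allylation (CrCl2, NaI, THF/DMF, high dilution) would then join C7 (the γ-carbon of the allylchromium) to the C6 aldehyde and return to 28. If the ring closure favours the anti carbinol, (1R,2E,6Z,9S,10S)-9-[(tert-butyldimethylsilyl)oxy]-3,7-dimethyl-10-(prop-1-en-2-yl)cyclodeca-2,6-dien-1-ol F2, Dess–Martin oxidation to (2E,6Z,9S,10R)-9-[(tert-butyldimethylsilyl)oxy]-3,7-dimethyl-10-(prop-1-en-2-yl)cyclodeca-2,6-dien-1-one F3 and Luche reduction (NaBH4, CeCl3·7H2O) from the face opposite to the C7 isopropenyl group would bring the material back to 28.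

2. Step 17. The conformational bias of the ten-membered ring may override the catalyst, so that oxygen is delivered to the wrong face of C1=C10, or oxygen transfer to the hindered ring alkene may be too slow. Fallback: a two-step anti addition and closure, which places the oxygen on the face opposite to the one a direct oxygen-transfer reagent reaches. From 33, NBS in aqueous acetone would give the bromohydrin (1S,4S,5S,6R,7S,8S,10S)-6-acetoxy-1-bromo-8-[(tert-butyldimethylsilyl)oxy]-4,5-epoxygermacran-10-ol F7 (bromonium ion on the exposed face, water at the tertiary C10 from the other face). DBU in CH2Cl2 would then close the oxirane by SN2 at C1 and return to 35.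

3. Step 12. Intermolecular etherification (oligomers) may outrun ring closure, or the hindered C12 chloride may react with allylic transposition. Fallback: the roles of the two termini are exchanged, so that the unhindered C6 chloride is the electrophile and the C12 alkoxide the nucleophile. From 19, DDQ would give ethyl (2Z,4S,6Z,10E)-4-[(tert-butyldimethylsilyl)oxy]-12-hydroxy-2,6,10-trimethyldodeca-2,6,10-trienoate F4. MsCl/LiCl/2,4,6-collidine would give ethyl (2Z,4S,6Z,10E)-4-[(tert-butyldimethylsilyl)oxy]-12-chloro-2,6,10-trimethyldodeca-2,6,10-trienoate F5, and i-Bu2AlH at −78 °C would give (2Z,4S,6Z,10E)-4-[(tert-butyldimethylsilyl)oxy]-12-chloro-2,6,10-trimethyldodeca-2,6,10-trien-1-ol F6. Cyclisation of its magnesium alkoxide (EtMgBr, THF/HMPA, high dilution) would return to 26.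

Further compounds
F1 | step 13 | (2E,6Z,9S,10Z)-9-[(tert-butyldimethylsilyl)oxy]-12-chloro-3,7,11-trimethyldodeca-2,6,10-trienal | ClC/C(C)=C\[C@@H](O[Si](C)(C)C(C)(C)C)C/C(C)=C\CC/C(C)=C/C=O
F2 | step 13 | (1R,2E,6Z,9S,10S)-9-[(tert-butyldimethylsilyl)oxy]-3,7-dimethyl-10-(prop-1-en-2-yl)cyclodeca-2,6-dien-1-ol | CC(C)(C)[Si](C)(C)O[C@H]1C/C(C)=C\CC/C(C)=C/[C@@H](O)[C@@H]1C(C)=C
F3 | step 13 | (2E,6Z,9S,10R)-9-[(tert-butyldimethylsilyl)oxy]-3,7-dimethyl-10-(prop-1-en-2-yl)cyclodeca-2,6-dien-1-one | CC(C)(C)[Si](C)(C)O[C@H]1C/C(C)=C\CC/C(C)=C/C(=O)[C@@H]1C(C)=C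
F4 | step 12 | ethyl (2Z,4S,6Z,10E)-4-[(tert-butyldimethylsilyl)oxy]-12-hydroxy-2,6,10-trimethyldodeca-2,6,10-trienoate | CCOC(=O)/C(C)=C\[C@@H](O[Si](C)(C)C(C)(C)C)C/C(C)=C\CC/C(C)=C/CO
F5 | step 12 | ethyl (2Z,4S,6Z,10E)-4-[(tert-butyldimethylsilyl)oxy]-12-chloro-2,6,10-trimethyldodeca-2,6,10-trienoate | CCOC(=O)/C(C)=C\[C@@H](O[Si](C)(C)C(C)(C)C)C/C(C)=C\CC/C(C)=C/CCl
F6 | step 12 | (2Z,4S,6Z,10E)-4-[(tert-butyldimethylsilyl)oxy]-12-chloro-2,6,10-trimethyldodeca-2,6,10-trien-1-ol | OC/C(C)=C\[C@@H](O[Si](C)(C)C(C)(C)C)C/C(C)=C\CC/C(C)=C/CCl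
F7 | step 17 | (1S,4S,5S,6R,7S,8S,10S)-6-acetoxy-1-bromo-8-[(tert-butyldimethylsilyl)oxy]-4,5-epoxygermacran-10-ol | CC(C)(C)[Si](C)(C)O[C@H]1C[C@](C)(O)[C@@H](Br)CC[C@]2(C)O[C@H]2[C@H](OC(C)=O)[C@@H]1C(C)C
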